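**Strategy.** The hexasubstituted central ring (ring B) is divided into three two-carbon units. Its two free hydroxyl oxygens, O-5' and O-6', sit on adjacent carbons and can therefore be tied through one silicon atom, which turns two aryl ynol ethers into a 1,6-diyne; the benzoate-bearing carbons C-2' and C-3' come from a diborylalkyne. One [2+2+2] cycloaddition then forms the C-5'–C-6', C-1'–C-2' and C-3'–C-4' bonds, closing ring B and a fused 1,3,2-dioxasilole ring, with boron marking the future benzoate positions. The precursor is a di-tert-butylsilylene-linked bis(ynol ether) that carries the outer phenols as benzyl ethers.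

Key step: step 3

Remark: the target is achiral and has no stereocentre; compounds 1, 2, 6 and 7 are taken as commercial.

**Step 1**
Reactants: 1 trichloroethylene; 2 isopropoxy pinacolborane (2-isopropoxy-4,4,5,5-tetramethyl-1,3,2-dioxaborolane)
Product: 5 bis(pinacolatoboryl)acetylene, via dilithioacetylene 3 (not isolated), via dilithium bis(isopropoxyborate) 4 (not isolated)
Conditions: n-BuLi (3 equiv), Et2O, −78 °C to rt; 2 (2 equiv), −78 °C to rt; HCl in Et2O, −78 °C to rt
Reagents that add atoms: none
Why: Deprotonation, loss of LiCl and two chlorine–lithium exchanges turn 1 into dilithioacetylene, which adds to two boron centres, and anhydrous HCl collapses the bis-ate complex with loss of isopropanol (borylation of a lithium acetylide with an alkoxyboronate, an established alkynylboronate preparation).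

**Step 2**
Reactants: 6 1-(benzyloxy)-4-ethynylbenzene; 7 di-tert-butylsilyl bis(trifluoromethanesulfonate)
Product: 10 di-tert-butylbis({[4-(benzyloxy)phenyl]ethynyl}oxy)silane, via lithium arylacetylide 8 (not isolated), via lithium arylynolate 9 (not isolated)
Conditions: n-BuLi, THF, −78 °C; t-BuOOLi (from t-BuOOH and LiN(SiMe3)2), −78 to 0 °C; 7 (0.45 equiv), −78 °C to rt; Et3N-deactivated silica
Reagents that add atoms: tert-butyl hydroperoxide, CC(C)(C)OO
Why: Oxygen transfer from lithium tert-butylperoxide to the lithium acetylide gives the ynolate, whose rod-shaped oxygen terminus should displace both triflates of the hindered silicon by O-silylation (the standard route to bulky silyl ynol ethers), while the by-products lithium tert-butoxide and hexamethyldisilazane are too hindered to compete at silicon.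

**Step 3**
Reactants: 10 di-tert-butylbis({[4-(benzyloxy)phenyl]ethynyl}oxy)silane; 5 bis(pinacolatoboryl)acetylene
Product: 11 4,7-bis[4-(benzyloxy)phenyl]-2,2-di-tert-butyl-5,6-bis(4,4,5,5-tetramethyl-1,3,2-dioxaborolan-2-yl)-1,3,2-benzodioxasilole
Conditions: [Rh(cod)2]BF4 (10 mol %), rac-BINAP (10 mol %), pre-activated with H2 then purged with Ar; 5 (3 equiv), (CH2Cl)2, slow addition of 10, rt to 60 °C
Reagents that add atoms: none
Why: Proposed new method: the cationic monovalent rhodium–bisphosphine fragment should bind both ynol ether triple bonds of 10 and couple them oxidatively to a rhodacyclopentadiene of trivalent rhodium with the aryl groups on the metal-bound carbons, after which alkyne 5 inserts and C–C reductive elimination releases arene 11; the closest known reaction type is the rhodium- or cobalt-catalysed [2+2+2] cycloaddition of tethered 1,6-diynes with alkynylboronates. Two rings close: the five-membered 1,3,2-dioxasilole ring by the intramolecular oxidative cyclisation that joins the two oxygen-bearing alkyne carbons, and the central benzene ring by the intermolecular insertion and reductive elimination that join each aryl-bearing carbon to a boryl carbon. No stereocentre is formed. The step needs chemoselectivity for cross-cyclotrimerisation over oligomerisation of the diyne, which is served by the three-atom O–Si–O tether with its two tert-butyl groups (a 1,6-diyne pre-folded by the Thorpe–Ingold effect), by slow addition of 10 to an excess of 5, and by the reluctance of the bulky alkyne 5 to trimerise with itself. Regiochemistry is not in question, because the tether forces the two oxygenated carbons to become neighbours and alkyne 5 is symmetric.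

**Step 4**
Reactants: 11 4,7-bis[4-(benzyloxy)phenyl]-2,2-di-tert-butyl-5,6-bis(4,4,5,5-tetramethyl-1,3,2-dioxaborolan-2-yl)-1,3,2-benzodioxasilole
Product: 13 4,7-bis[4-(benzyloxy)phenyl]-2,2-di-tert-butyl-1,3,2-benzodioxasilole-5,6-diol, via aryl bis(borate) 12 (not isolated)
Conditions: Me3NO (anhydrous, 5 equiv), THF, 60 °C, Ar; then pH 7 phosphate buffer, rt, degassed
Reagents that add atoms: trimethylamine N-oxide, C[N+](C)(C)[O-]
Why: The N-oxide oxygen adds to each boron and the aryl group migrates from boron to oxygen with loss of trimethylamine (amine-oxide oxidation of an arylboronic ester by 1,2-metallate shift), and the aryl borates hydrolyse at neutral pH, so neither the base-labile silylene nor the oxidation-prone catechol meets alkaline peroxide.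

**Step 5**
Reactants: 13 4,7-bis[4-(benzyloxy)phenyl]-2,2-di-tert-butyl-1,3,2-benzodioxasilole-5,6-diol
Product: 14 4,7-bis[4-(benzyloxy)phenyl]-2,2-di-tert-butyl-1,3,2-benzodioxasilole-5,6-diyl dibenzoate
Conditions: BzCl (3 equiv), pyridine, DMAP (cat.), CH2Cl2, 0 °C to rt, Ar
Reagents that add atoms: benzoyl chloride, O=C(Cl)c1ccccc1
Why: DMAP-catalysed acylation through the N-benzoylpyridinium ion (Steglich-type nucleophilic catalysis) should esterify both hindered phenols, and the silylene and benzyl ethers are inert to acyl chloride and pyridine.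

**Step 6**
Reactants: 14 4,7-bis[4-(benzyloxy)phenyl]-2,2-di-tert-butyl-1,3,2-benzodioxasilole-5,6-diyl dibenzoate
Product: 15 4,4''-bis(benzyloxy)-5',6'-dihydroxy-[1,1':4',1''-terphenyl]-2',3'-diyl dibenzoate
Conditions: HF·pyridine, pyridine, THF, 0 °C
Reagents that add atoms: none
Why: Fluoride-mediated desilylation cleaves the strained Si–O(aryl) bonds of the five-membered silylene, the buffered medium spares aryl benzoates and benzyl ethers, and benzoyl migration is not possible because each freed hydroxyl is separated from the nearest benzoate by an aryl-bearing ring carbon.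

**Step 7**
Reactants: 15 4,4''-bis(benzyloxy)-5',6'-dihydroxy-[1,1':4',1''-terphenyl]-2',3'-diyl dibenzoate
Product: 16 4,4'',5',6'-tetrahydroxy-[1,1':4',1''-terphenyl]-2',3'-diyl dibenzoate (CNP0216579.0)
Conditions: H2 (1 atm), 10% Pd/C, EtOAc, rt
Reagents that add atoms: none
Why: Hydrogenolysis of the two benzylic C–O bonds over palladium on carbon should free the outer phenols, while aryl benzoates and the catechol are inert under these neutral conditions.

**Compound list**
1 | trichloroethylene | ClC=C(Cl)Cl | starting material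
2 | 2-isopropoxy-4,4,5,5-tetramethyl-1,3,2-dioxaborolane | CC(C)OB1OC(C)(C)C(C)(C)O1 | starting material
3 | dilithioacetylene | [Li]C#C[Li] | intermediate
4 | dilithium ethyne-1,2-diylbis(isopropoxy pinacol borate) | CC(C)O[B-]1(C#C[B-]2(OC(C)C)OC(C)(C)C(C)(C)O2)OC(C)(C)C(C)(C)O1.[Li+].[Li+] | intermediate
5 | bis(pinacolatoboryl)acetylene | CC1(C)OB(C#CB2OC(C)(C)C(C)(C)O2)OC1(C)C | intermediate
6 | 1-(benzyloxy)-4-ethynylbenzene | C#Cc1ccc(OCc2ccccc2)cc1 | starting material
7 | di-tert-butylsilyl bis(trifluoromethanesulfonate) | CC(C)(C)[Si](OS(=O)(=O)C(F)(F)F)(OS(=O)(=O)C(F)(F)F)C(C)(C)C | starting material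
8 | lithium [4-(benzyloxy)phenyl]acetylide | [Li]C#Cc1ccc(OCc2ccccc2)cc1 | intermediate
9 | lithium 2-[4-(benzyloxy)phenyl]ethynolate | [Li+].[O-]C#Cc1ccc(OCc2ccccc2)cc1 | intermediate
10 | di-tert-butylbis({[4-(benzyloxy)phenyl]ethynyl}oxy)silane | CC(C)(C)[Si](OC#Cc1ccc(OCc2ccccc2)cc1)(OC#Cc1ccc(OCc2ccccc2)cc1)C(C)(C)C | intermediate
11 | 4,7-bis[4-(benzyloxy)phenyl]-2,2-di-tert-butyl-5,6-bis(pinacolatoboryl)-1,3,2-benzodioxasilole | CC(C)(C)[Si]1(C(C)(C)C)Oc2c(O1)c(-c1ccc(OCc3ccccc3)cc1)c(B1OC(C)(C)C(C)(C)O1)c(B1OC(C)(C)C(C)(C)O1)c2-c1ccc(OCc2ccccc2)cc1 | intermediate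
12 | 4,7-bis[4-(benzyloxy)phenyl]-2,2-di-tert-butyl-5,6-bis[(pinacolatoboryl)oxy]-1,3,2-benzodioxasilole | CC(C)(C)[Si]1(C(C)(C)C)Oc2c(O1)c(-c1ccc(OCc3ccccc3)cc1)c(OB1OC(C)(C)C(C)(C)O1)c(OB1OC(C)(C)C(C)(C)O1)c2-c1ccc(OCc2ccccc2)cc1 | intermediate
13 | 4,7-bis[4-(benzyloxy)phenyl]-2,2-di-tert-butyl-1,3,2-benzodioxasilole-5,6-diol | CC(C)(C)[Si]1(C(C)(C)C)Oc2c(O1)c(-c1ccc(OCc3ccccc3)cc1)c(O)c(O)c2-c1ccc(OCc2ccccc2)cc1 | intermediate
14 | 4,7-bis[4-(benzyloxy)phenyl]-2,2-di-tert-butyl-1,3,2-benzodioxasilole-5,6-diyl dibenzoate | CC(C)(C)[Si]1(C(C)(C)C)Oc2c(O1)c(-c1ccc(OCc3ccccc3)cc1)c(OC(=O)c1ccccc1)c(OC(=O)c1ccccc1)c2-c1ccc(OCc2ccccc2)cc1 | intermediate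
15 | 4,4''-bis(benzyloxy)-5',6'-dihydroxy-[1,1':4',1''-terphenyl]-2',3'-diyl dibenzoate | O=C(Oc1c(OC(=O)c2ccccc2)c(-c2ccc(OCc3ccccc3)cc2)c(O)c(O)c1-c1ccc(OCc2ccccc2)cc1)c1ccccc1 | intermediate
16 | 4,4'',5',6'-tetrahydroxy-[1,1':4',1''-terphenyl]-2',3'-diyl dibenzoate | O=C(Oc1c(OC(=O)c2ccccc2)c(-c2ccc(O)cc2)c(O)c(O)c1-c1ccc(O)cc1)c1ccccc1 | target

**Step count.** Total steps: 7. Longest linear sequence: 6 steps (6 → 10 → 11 → 13 → 14 → 15 → 16); the branch 1 → 5 adds one step before the convergent step 3.

**Steps most likely to fail**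

1. Step 3 (the proposed new method). The electron-rich bis(ynol ether) may be consumed at the cationic metal by silyl migration to ketenes or by oligomerisation before oxidative coupling, or insertion of the bulky diborylalkyne into the crowded rhodacycle may stall. The fallback uses known chemistry only, sets out from silyl bis(triflate) 7 and returns at diol 13. Commercial tetrabromo-1,4-benzoquinone (O=C1C(Br)=C(Br)C(=O)C(Br)=C1Br) with NaOMe in MeOH should give 2,5-dibromo-3,6-dimethoxy-1,4-benzoquinone F1 by addition–elimination. Double Suzuki–Miyaura coupling with commercial 4-(benzyloxy)phenylboronic acid (OB(O)c1ccc(OCc2ccccc2)cc1; PdCl2(dppf), K2CO3, dioxane/H2O) should give 2,5-bis[4-(benzyloxy)phenyl]-3,6-dimethoxy-1,4-benzoquinone F2. Aqueous NaOH then hydrolyses the two vinylogous methyl esters to 2,5-bis[4-(benzyloxy)phenyl]-3,6-dihydroxy-1,4-benzoquinone F3, and Na2S2O4 under argon reduces it to 3,6-bis[4-(benzyloxy)phenyl]benzene-1,2,4,5-tetraol F4. Treatment with 7 (1 equiv) and 2,6-lutidine at low temperature silylates one pair of neighbouring hydroxyls to give 13; a silylene can only bridge two ortho oxygens, so the mono-silylene is a single constitutional isomer, and any bis-silylene is recycled with HF·pyridine.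

2. Step 2. Incomplete oxygen transfer from the peroxide would leave acetylide that caps silicon irreversibly through carbon; the second triflate displacement at the crowded silicon may also lag. The fallback sets out from silyl bis(triflate) 7 and returns at diyne 10, generating the ynolate without any acetylide. Commercial methyl 4-(benzyloxy)benzoate (COC(=O)c1ccc(OCc2ccccc2)cc1) is treated with dibromomethyllithium (CH2Br2, lithium 2,2,6,6-tetramethylpiperidide, THF, −78 °C), then LiN(SiMe3)2 and n-BuLi. The lithium 1-[4-(benzyloxy)phenyl]-2,2-dibromoethenolate F5 formed in the flask undergoes bromine–lithium exchange and 1,2-aryl shift on warming (Kowalski ester homologation) to the same ynolate 9. After residual organolithium has decayed at room temperature, 7 is added as in step 2 to give 10.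

3. Step 4. Oxygen insertion at the second, doubly flanked boronate may remain incomplete, or hydrolytic loss of the silylene during work-up may be followed by air oxidation of the electron-rich catechol. The fallback sets out from 11 and returns at 15 by reversing the roles of the two oxygen pairs, which differ only in their acylation. HF·pyridine (pyridine, THF, 0 °C) removes the silylene first to give 3,6-bis[4-(benzyloxy)phenyl]-4,5-bis(pinacolatoboryl)benzene-1,2-diol F6; the hindered pinacol boronates should be slow to fluorinate. Benzoylation (BzCl, pyridine, DMAP) gives 3,6-bis[4-(benzyloxy)phenyl]-4,5-bis(pinacolatoboryl)-1,2-phenylene dibenzoate F7. Oxidation with Me3NO in THF then proceeds through 3,6-bis[4-(benzyloxy)phenyl]-4,5-bis[(pinacolatoboryl)oxy]-1,2-phenylene dibenzoate F8 (not isolated), which hydrolyses in pH 7 buffer to 15. The catechol is thus formed on a silicon-free, less electron-rich ring.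

**Further compounds**
F1 | step 3 | 2,5-dibromo-3,6-dimethoxy-1,4-benzoquinone | COC1=C(Br)C(=O)C(OC)=C(Br)C1=O
F2 | step 3 | 2,5-bis[4-(benzyloxy)phenyl]-3,6-dimethoxy-1,4-benzoquinone | COC1=C(c2ccc(OCc3ccccc3)cc2)C(=O)C(OC)=C(c2ccc(OCc3ccccc3)cc2)C1=O
F3 | step 3 | 2,5-bis[4-(benzyloxy)phenyl]-3,6-dihydroxy-1,4-benzoquinone | OC1=C(c2ccc(OCc3ccccc3)cc2)C(=O)C(O)=C(c2ccc(OCc3ccccc3)cc2)C1=O
F4 | step 3 | 3,6-bis[4-(benzyloxy)phenyl]benzene-1,2,4,5-tetraol | Oc1c(O)c(-c2ccc(OCc3ccccc3)cc2)c(O)c(O)c1-c1ccc(OCc2ccccc2)cc1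
F5 | step 2 | lithium 1-[4-(benzyloxy)phenyl]-2,2-dibromoethenolate | [Li+].[O-]C(=C(Br)Br)c1ccc(OCc2ccccc2)cc1
F6 | step 4 | 3,6-bis[4-(benzyloxy)phenyl]-4,5-bis(pinacolatoboryl)benzene-1,2-diol | Oc1c(O)c(-c2ccc(OCc3ccccc3)cc2)c(B2OC(C)(C)C(C)(C)O2)c(B2OC(C)(C)C(C)(C)O2)c1-c1ccc(OCc2ccccc2)cc1
F7 | step 4 | 3,6-bis[4-(benzyloxy)phenyl]-4,5-bis(pinacolatoboryl)-1,2-phenylene dibenzoate | O=C(Oc1c(OC(=O)c2ccccc2)c(-c2ccc(OCc3ccccc3)cc2)c(B2OC(C)(C)C(C)(C)O2)c(B2OC(C)(C)C(C)(C)O2)c1-c1ccc(OCc2ccccc2)cc1)c1ccccc1
F8 | step 4 | 3,6-bis[4-(benzyloxy)phenyl]-4,5-bis[(pinacolatoboryl)oxy]-1,2-phenylene dibenzoate | O=C(Oc1c(OC(=O)c2ccccc2)c(-c2ccc(OCc3ccccc3)cc2)c(OB2OC(C)(C)C(C)(C)O2)c(OB2OC(C)(C)C(C)(C)O2)c1-c1ccc(OCc2ccccc2)cc1)c1ccccc1
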